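A direct plan would open a donor–acceptor cyclopropane: organocatalytic cyclopropanation of a ring C cinnamaldehyde with an α-bromo-β-keto ester of ring A, adjustment to the cyclopropane diester A1, then In(OTf)3-induced ring opening and closure onto ring A (C1–C8a) to the enol diester A2.
The C4 oxygen would then be removed, the core phenol A3 unmasked, and the third caffeate unit added by carbenoid O–H insertion and Still–Gennari olefination before saponification and debenzylation.
Its weakest steps would be:
(1) the ring opening/arylation A1 → A2: it has no close precedent, it would have to choose one of three cyclopropane bonds, C- over O-capture and one of two ortho positions at once, and it would set C1 through a free benzylic cation after two of the three stereocentres bought in the cyclopropanation are discarded;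
(2) the stretch that builds nothing: aldehyde to acid to ester, then enol triflate and palladium–formate reduction only to delete the C4 oxygen that the keto ester brought in, plus an acetate put on and taken off;
(3) the ten-step linear run to the simple phenol A3, which puts the fragment coupling behind the longest sequence.

**Retrosynthetic overview**
Numbering: dihydronaphthalene C1–C8a (ring A benzo, ring B C1–C4), ring C on C1 (C1'–C6'), ring D in the side chain. Ring B is cut at C1–C2 and C3–C4: the vicinal carboxyl groups on C2/C3 are a fumarate, and C1 and C4 are the benzylic termini of an o-quinodimethane of ring A.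
A photoenolization/Diels–Alder reaction of the 2-benzylbenzaldehyde 7 with the fumarate 10 of methyl (S)-mandelate forms both bonds, closes ring B and sets C1; 7 comes in one step by palladium-catalysed arylation of the methyl group of aldehyde 3 (C1–C1').
The C4 hydroxyl then leaves as water to give C3=C4 (no redox step); in the same flask methoxide removes auxiliary and acetate and relays the configuration from C1 to C2 (trans). This relay is a correction under thermodynamic control and is the main stereochemical risk of the route.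
Ring order: A and C given and joined at C1, ring B by [4+2], ring D appended last (O–H insertion, Still–Gennari olefination). There is no cyclopropane, no cation at C1, no C4 oxygen to delete, and phenol 15 is five linear steps from 4-methylcatechol.

Key step: step 7

Assumption: the (S)-mandelate fumarate is taken to make the aryl-bearing carbon R, the sense expected for aryl-substituted hydroxy-o-quinodimethanes with this auxiliary; if it proved opposite, methyl (R)-mandelate would be used in step 6.

**Route**

Step 1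
Reactants: 1 4-methylcatechol (4-methylbenzene-1,2-diol)
Product: 2 1,2-diisopropoxy-4-methylbenzene
Conditions: 2-bromopropane (3 equiv), K2CO3 (3 equiv), DMF, 70 °C
Reagents that add atoms: 2-bromopropane, CC(C)Br
Why: Williamson ether synthesis on both phenols; isopropyl ethers have no benzylic C–H bonds, should survive the silver and acid of step 5, light and base, and are removed by BCl3 at the end.

Step 2
Reactants: 2 1,2-diisopropoxy-4-methylbenzene
Product: 3 4,5-diisopropoxy-2-methylbenzaldehyde
Conditions: POCl3 (1.5 equiv), DMF, 0 → 80 °C; then aqueous NaOAc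
Reagents that add atoms: N,N-dimethylformamide, CN(C)C=O; water, O
Why: Vilsmeier–Haack formylation at the only free position para to an ether oxygen, which is also ortho to the methyl group (the course expected for 3,4-dialkoxytoluenes).

Step 3
Reactants: 4 2-isopropoxyphenol
Product: 5 2-isopropoxyphenyl acetate
Conditions: Ac2O (1.2 equiv), pyridine, DMAP (2 mol %), CH2Cl2, rt
Reagents that add atoms: acetic anhydride, CC(=O)OC(C)=O
Why: O-acetylation (nucleophilic acyl substitution); the acetate masks the future O3' and makes its oxygen the weaker director for step 4.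

Step 4
Reactants: 5 2-isopropoxyphenyl acetate
Product: 6 5-iodo-2-isopropoxyphenyl acetate
Conditions: NIS (1.05 equiv), CF3CO2H (0.3 equiv), MeCN, rt
Reagents that add atoms: N-iodosuccinimide, O=C1CCC(=O)N1I
Why: Electrophilic aromatic iodination para to the stronger donor, the isopropoxy group, as in the halogenation of guaiacol acetate, which places iodine at the future C1'.

Step 5
Reactants: 3 4,5-diisopropoxy-2-methylbenzaldehyde; 6 5-iodo-2-isopropoxyphenyl acetate
Product: 7 5-[(2-formyl-4,5-diisopropoxyphenyl)methyl]-2-isopropoxyphenyl acetate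
Conditions: Pd(OAc)2 (10 mol %), glycine (40 mol %), AgOCOCF3 (1.5 equiv), (CF3)2CHOH/AcOH (9:1), 90 °C
Reagents that add atoms: none
Why: Palladium-catalysed C(sp3)–H arylation of a 2-methylbenzaldehyde with a transient directing group: the glycine imine guides divalent palladium into the ortho-methyl C–H bond (six-membered palladacycle), oxidative addition of 6 and reductive elimination from tetravalent palladium form the C1–C1' bond, and silver takes up iodide, while aldehyde, acetate and ethers should not be touched.

Step 6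
Reactants: 8 fumaryl chloride; 9 methyl (S)-mandelate
Product: 10 bis[(1S)-2-methoxy-2-oxo-1-phenylethyl] (2E)-but-2-enedioate
Conditions: 9 (2.1 equiv), pyridine (2.2 equiv), CH2Cl2, −20 → 0 °C
Reagents that add atoms: methyl (S)-mandelate (second equivalent of 9), COC(=O)[C@@H](O)c1ccccc1
Why: Twofold alcoholysis of the diacid chloride (nucleophilic acyl substitution): each of the two acyl chloride groups is taken by one molecule of the secondary alcohol 9, so two equivalents of 9 are consumed per fumaryl chloride, and the weak base at low temperature should leave the mandelate stereocentres and the E double bond untouched.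

Step 7
Reactants: 7 5-[(2-formyl-4,5-diisopropoxyphenyl)methyl]-2-isopropoxyphenyl acetate; 10 bis[(1S)-2-methoxy-2-oxo-1-phenylethyl] (2E)-but-2-enedioate
Product: 12 bis[(1S)-2-methoxy-2-oxo-1-phenylethyl] (1R,2R,3S,4R)-1-(3-acetoxy-4-isopropoxyphenyl)-4-hydroxy-6,7-diisopropoxy-1,2,3,4-tetrahydronaphthalene-2,3-dicarboxylate, via dienol 11 (not isolated)
Conditions: hν (365 nm, Pyrex), 10 (1.5 equiv), toluene (0.02 M, degassed), 20 °C
Reagents that add atoms: none
Why: Excitation of the aryl aldehyde is followed by 1,5-hydrogen transfer from the doubly benzylic CH2 to the carbonyl oxygen, and the 1,4-biradical relaxes to the long-lived (E,E)-dienol 11 (hydroxyl and aryl both outward), which the fumarate traps in a thermal [4π+2π] cycloaddition before it reverts to 7. The closest known reaction type is the photoenolization/Diels–Alder reaction of 2-benzylbenzaldehydes with fumarates, including chiral fumarates of α-hydroxy esters used for aryltetralin lignans. Ring B closes through one concerted six-membered transition state that forms C1–C2 and C3–C4 together and restores the aromaticity of ring A. C1 is controlled by the auxiliary: the dienol hydroxyl should hydrogen-bond to a mandelate ester carbonyl, so the diene meets one face of the fumarate only, taken here to give (R)-C1. C2 follows from the endo position of the ester next to the aryl terminus (aryl and C2 ester cis), C3 from the E geometry of the fumarate and C4 from the E-dienol; C3 and C4 are erased and C2 is inverted in step 8. The step needs trapping to beat reketonisation and sensitised E/Z isomerisation of 10 (excess dienophile, dilution, no oxygen, light that only the aldehyde absorbs); regiochemistry is no issue because the dienophile is twofold-symmetric.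

Step 8
Reactants: 12 bis[(1S)-2-methoxy-2-oxo-1-phenylethyl] (1R,2R,3S,4R)-1-(3-acetoxy-4-isopropoxyphenyl)-4-hydroxy-6,7-diisopropoxy-1,2,3,4-tetrahydronaphthalene-2,3-dicarboxylate
Product: 15 dimethyl (1R,2S)-1-(3-hydroxy-4-isopropoxyphenyl)-6,7-diisopropoxy-1,2-dihydronaphthalene-2,3-dicarboxylate, via mesylate 13 (not isolated), via cis-dihydronaphthalene 14 (not isolated)
Conditions: MsCl (1.5 equiv), Et3N (3 equiv), CH2Cl2, 0 °C; then NaOMe (4 equiv), MeOH, 0 °C → rt
Reagents that add atoms: sodium methoxide, C[O-].[Na+]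
Why: The benzylic mesylate loses methanesulfonate toward C3 by E1cB elimination through the ester enolate, methoxide then cleaves the activated mandelate esters and the aryl acetate by transesterification and epimerises C2 through its ester dienolate, so that C2 is set under thermodynamic control by C1: in the trans isomer the aryl group and the C2 ester are both pseudoaxial and free of peri and allylic strain.

Step 9
Reactants: 16 methyl bis(2,2,2-trifluoroethyl)phosphonoacetate
Product: 17 methyl diazo[bis(2,2,2-trifluoroethoxy)phosphoryl]acetate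
Conditions: 4-acetamidobenzenesulfonyl azide, DBU, MeCN, 0 °C → rt
Reagents that add atoms: 4-acetamidobenzenesulfonyl azide, CC(=O)Nc1ccc(S(=O)(=O)N=[N+]=[N-])cc1
Why: Regitz diazo transfer to the acidic methylene group of the commercial Still–Gennari phosphonate.

Step 10
Reactants: 15 dimethyl (1R,2S)-1-(3-hydroxy-4-isopropoxyphenyl)-6,7-diisopropoxy-1,2-dihydronaphthalene-2,3-dicarboxylate; 17 methyl diazo[bis(2,2,2-trifluoroethoxy)phosphoryl]acetate
Product: 18 dimethyl (1R,2S)-1-[3-{[bis(2,2,2-trifluoroethoxy)phosphoryl](methoxycarbonyl)methoxy}-4-isopropoxyphenyl]-6,7-diisopropoxy-1,2-dihydronaphthalene-2,3-dicarboxylate (both epimers at the side-chain carbon)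
Conditions: Rh2(OAc)4 (2 mol %), toluene, 80 °C, slow addition of 17
Reagents that add atoms: none
Why: Rhodium carbenoid O–H insertion into the only free phenol, which should be faster than attack on the electron-poor C3=C4 bond or on C–H bonds; the new side-chain stereocentre forms as a mixture and disappears in step 11.

Step 11
Reactants: 18 dimethyl (1R,2S)-1-[3-{[bis(2,2,2-trifluoroethoxy)phosphoryl](methoxycarbonyl)methoxy}-4-isopropoxyphenyl]-6,7-diisopropoxy-1,2-dihydronaphthalene-2,3-dicarboxylate; 19 3,4-bis(benzyloxy)benzaldehyde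
Product: 20 dimethyl (1R,2S)-1-[3-{[(E)-2-[3,4-bis(benzyloxy)phenyl]-1-(methoxycarbonyl)ethenyl]oxy}-4-isopropoxyphenyl]-6,7-diisopropoxy-1,2-dihydronaphthalene-2,3-dicarboxylate
Conditions: KN(SiMe3)2 (1.0 equiv), 18-crown-6 (4 equiv), THF, −78 °C; then 19, −78 → −40 °C
Reagents that add atoms: none
Why: Still–Gennari variant of the Horner–Wadsworth–Emmons reaction: with trifluoroethyl phosphonate esters and a dissociated potassium ion the first adduct collapses faster than it reverts, which should place ring D cis to the ester (the E isomer, since O3' outranks the ester carbon), and the one equivalent of base is consumed by the phosphonate C–H, far more acidic than C2–H.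

Step 12
Reactants: 20 dimethyl (1R,2S)-1-[3-{[(E)-2-[3,4-bis(benzyloxy)phenyl]-1-(methoxycarbonyl)ethenyl]oxy}-4-isopropoxyphenyl]-6,7-diisopropoxy-1,2-dihydronaphthalene-2,3-dicarboxylate
Product: 21 (1R,2S)-1-[3-{[(E)-2-[3,4-bis(benzyloxy)phenyl]-1-carboxyethenyl]oxy}-4-isopropoxyphenyl]-6,7-diisopropoxy-1,2-dihydronaphthalene-2,3-dicarboxylic acid
Conditions: LiOH (15 equiv), THF/MeOH/H2O, argon, rt → 40 °C; then 1 M HCl, 0 °C
Reagents that add atoms: lithium hydroxide, [Li+].[OH-]
Why: Saponification (BAc2) of the three methyl esters while all phenols are still ethers, so that no free catechol meets base; C2 already has the thermodynamically favoured trans configuration.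

Step 13
Reactants: 21 (1R,2S)-1-[3-{[(E)-2-[3,4-bis(benzyloxy)phenyl]-1-carboxyethenyl]oxy}-4-isopropoxyphenyl]-6,7-diisopropoxy-1,2-dihydronaphthalene-2,3-dicarboxylic acid
Product: 22 (1R,2S)-1-[3-{[(E)-1-carboxy-2-(3,4-dihydroxyphenyl)ethenyl]oxy}-4-hydroxyphenyl]-6,7-dihydroxy-1,2-dihydronaphthalene-2,3-dicarboxylic acid (CNP0241205.1)
Conditions: BCl3 (20 equiv), C6HMe5 (15 equiv), CH2Cl2, −78 → 0 °C; then aqueous THF
Reagents that add atoms: none
Why: Lewis acid cleavage of the two benzyl and three isopropyl aryl ethers: BCl3 coordinates each ether oxygen, the benzyl cations are taken up by pentamethylbenzene (Friedel–Crafts alkylation) and the isopropyl groups leave as 2-chloropropane, while at or below 0 °C the two alkenes, the aryl vinyl ether bond and both stereocentres should remain untouched.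

**Compound list**
1 | 4-methylcatechol | Cc1ccc(O)c(O)c1 | starting material
2 | 1,2-diisopropoxy-4-methylbenzene | Cc1ccc(OC(C)C)c(OC(C)C)c1 | intermediate
3 | 4,5-diisopropoxy-2-methylbenzaldehyde | Cc1cc(OC(C)C)c(OC(C)C)cc1C=O | intermediate
4 | 2-isopropoxyphenol | CC(C)Oc1ccccc1O | starting material
5 | 2-isopropoxyphenyl acetate | CC(=O)Oc1ccccc1OC(C)C | intermediate
6 | 5-iodo-2-isopropoxyphenyl acetate | CC(=O)Oc1cc(I)ccc1OC(C)C | intermediate
7 | 5-[(2-formyl-4,5-diisopropoxyphenyl)methyl]-2-isopropoxyphenyl acetate | CC(=O)Oc1cc(Cc2cc(OC(C)C)c(OC(C)C)cc2C=O)ccc1OC(C)C | intermediate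
8 | fumaryl chloride | O=C(Cl)/C=C/C(=O)Cl | starting material
9 | methyl (S)-mandelate | COC(=O)[C@@H](O)c1ccccc1 | starting material
10 | bis[(1S)-2-methoxy-2-oxo-1-phenylethyl] (2E)-but-2-enedioate | COC(=O)[C@@H](OC(=O)/C=C/C(=O)O[C@H](C(=O)OC)c1ccccc1)c1ccccc1 | intermediate
11 | (E,E)-dienol, 5-{(E)-[(6E)-6-(hydroxymethylidene)-3,4-diisopropoxycyclohexa-2,4-dien-1-ylidene]methyl}-2-isopropoxyphenyl acetate | O/C=C1\C=C(OC(C)C)C(OC(C)C)=C/C1=C\c1ccc(OC(C)C)c(OC(C)=O)c1 | intermediate
12 | bis[(1S)-2-methoxy-2-oxo-1-phenylethyl] (1R,2R,3S,4R)-1-(3-acetoxy-4-isopropoxyphenyl)-4-hydroxy-6,7-diisopropoxy-1,2,3,4-tetrahydronaphthalene-2,3-dicarboxylate | COC(=O)[C@@H](OC(=O)[C@@H]1[C@@H](O)c2cc(OC(C)C)c(OC(C)C)cc2[C@@H](c2ccc(OC(C)C)c(OC(C)=O)c2)[C@H]1C(=O)O[C@H](C(=O)OC)c1ccccc1)c1ccccc1 | intermediate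
13 | bis[(1S)-2-methoxy-2-oxo-1-phenylethyl] (1R,2R,3S,4R)-1-(3-acetoxy-4-isopropoxyphenyl)-6,7-diisopropoxy-4-[(methylsulfonyl)oxy]-1,2,3,4-tetrahydronaphthalene-2,3-dicarboxylate | COC(=O)[C@@H](OC(=O)[C@@H]1[C@@H](OS(C)(=O)=O)c2cc(OC(C)C)c(OC(C)C)cc2[C@@H](c2ccc(OC(C)C)c(OC(C)=O)c2)[C@H]1C(=O)O[C@H](C(=O)OC)c1ccccc1)c1ccccc1 | intermediate
14 | bis[(1S)-2-methoxy-2-oxo-1-phenylethyl] (1R,2R)-1-(3-acetoxy-4-isopropoxyphenyl)-6,7-diisopropoxy-1,2-dihydronaphthalene-2,3-dicarboxylate (cis) | COC(=O)[C@@H](OC(=O)C1=Cc2cc(OC(C)C)c(OC(C)C)cc2[C@@H](c2ccc(OC(C)C)c(OC(C)=O)c2)[C@H]1C(=O)O[C@H](C(=O)OC)c1ccccc1)c1ccccc1 | intermediate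
15 | dimethyl (1R,2S)-1-(3-hydroxy-4-isopropoxyphenyl)-6,7-diisopropoxy-1,2-dihydronaphthalene-2,3-dicarboxylate | COC(=O)C1=Cc2cc(OC(C)C)c(OC(C)C)cc2[C@@H](c2ccc(OC(C)C)c(O)c2)[C@@H]1C(=O)OC | intermediate
16 | methyl bis(2,2,2-trifluoroethyl)phosphonoacetate | COC(=O)CP(=O)(OCC(F)(F)F)OCC(F)(F)F | starting material
17 | methyl diazo[bis(2,2,2-trifluoroethoxy)phosphoryl]acetate | COC(=O)C(=[N+]=[N-])P(=O)(OCC(F)(F)F)OCC(F)(F)F | intermediate
18 | dimethyl (1R,2S)-1-[3-{[bis(2,2,2-trifluoroethoxy)phosphoryl](methoxycarbonyl)methoxy}-4-isopropoxyphenyl]-6,7-diisopropoxy-1,2-dihydronaphthalene-2,3-dicarboxylate (both epimers at the side-chain carbon) | COC(=O)C1=Cc2cc(OC(C)C)c(OC(C)C)cc2[C@@H](c2ccc(OC(C)C)c(OC(C(=O)OC)P(=O)(OCC(F)(F)F)OCC(F)(F)F)c2)[C@@H]1C(=O)OC | intermediate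
19 | 3,4-bis(benzyloxy)benzaldehyde | O=Cc1ccc(OCc2ccccc2)c(OCc2ccccc2)c1 | starting material
20 | dimethyl (1R,2S)-1-[3-{[(E)-2-[3,4-bis(benzyloxy)phenyl]-1-(methoxycarbonyl)ethenyl]oxy}-4-isopropoxyphenyl]-6,7-diisopropoxy-1,2-dihydronaphthalene-2,3-dicarboxylate | COC(=O)C1=Cc2cc(OC(C)C)c(OC(C)C)cc2[C@@H](c2ccc(OC(C)C)c(O/C(=C/c3ccc(OCc4ccccc4)c(OCc4ccccc4)c3)C(=O)OC)c2)[C@@H]1C(=O)OC | intermediate
21 | (1R,2S)-1-[3-{[(E)-2-[3,4-bis(benzyloxy)phenyl]-1-carboxyethenyl]oxy}-4-isopropoxyphenyl]-6,7-diisopropoxy-1,2-dihydronaphthalene-2,3-dicarboxylic acid | O=C(O)C1=Cc2cc(OC(C)C)c(OC(C)C)cc2[C@@H](c2ccc(OC(C)C)c(O/C(=C/c3ccc(OCc4ccccc4)c(OCc4ccccc4)c3)C(=O)O)c2)[C@@H]1C(=O)O | intermediate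
22 | (1R,2S)-1-[3-{[(E)-1-carboxy-2-(3,4-dihydroxyphenyl)ethenyl]oxy}-4-hydroxyphenyl]-6,7-dihydroxy-1,2-dihydronaphthalene-2,3-dicarboxylic acid | O=C(O)C1=Cc2cc(O)c(O)cc2[C@@H](c2ccc(O)c(O/C(=C/c3ccc(O)c(O)c3)C(=O)O)c2)[C@@H]1C(=O)O | target

**Step count and risks**
Total step count: 13. Longest linear sequence: 9 steps (1, 2, 5, 7, 8, 10, 11, 12, 13).

Steps most likely to fail:

Step 7 (key step). The dienol 11 may revert to 7 faster than it is trapped, and energy transfer from the excited aldehyde may isomerise the fumarate, so that conversion stalls and maleate-derived adducts erode the diastereomer ratio. As a fallback the photochemistry would be separated from the cycloaddition. Setting out from 7, irradiation in benzene saturated with sulfur dioxide should trap 11 by cheletropic addition as the cyclic sulfone cis-1-(3-acetoxy-4-isopropoxyphenyl)-3-hydroxy-5,6-diisopropoxy-1,3-dihydro-2-benzothiophene 2,2-dioxide F1. Heating F1 with 10 in toluene at 80 °C in the dark would extrude SO2, release 11 slowly beside the undisturbed E dienophile, and give 12, where the route is rejoined.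

Step 8. During the base-mediated equilibration the C2 dienolate can also be protonated at C4; the 1,4-dihydro tautomer so formed has an acidic, doubly benzylic C1–H, so long exposure to methoxide would erode the configuration at C1, while short exposure may leave methanolysis or the cis-to-trans relay incomplete. As a fallback the relay would be done before the C3=C4 bond exists. Setting out from 12, silylation (TBSOTf, 2,6-lutidine) would give the silyl ether bis[(1S)-2-methoxy-2-oxo-1-phenylethyl] (1R,2R,3S,4R)-1-(3-acetoxy-4-isopropoxyphenyl)-4-[(tert-butyldimethylsilyl)oxy]-6,7-diisopropoxy-1,2,3,4-tetrahydronaphthalene-2,3-dicarboxylate F2. NaOMe in MeOH would then exchange the esters, remove the acetate and equilibrate C2 and C3 of the saturated diester, where C1–H is not activated, to the 1,2-trans diester dimethyl (1R,2S,3R,4R)-4-[(tert-butyldimethylsilyl)oxy]-1-(3-hydroxy-4-isopropoxyphenyl)-6,7-diisopropoxy-1,2,3,4-tetrahydronaphthalene-2,3-dicarboxylate F3. TsOH·H2O in toluene at 60 °C would finally remove the silyl group and expel water through the benzylic cation at C4 (E1) to give 15, with no base at the alkene stage.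

Step 5. Protodeiodination or homocoupling of the electron-rich iodide, palladation of ring positions, or acidolysis of the ethers in hot hexafluoroisopropanol may outrun the slow palladation of the methyl group. As a fallback the same bond would be made by anionic chemistry. Setting out from 3, condensation with cyclohexylamine would give the imine (E)-N-cyclohexyl-1-(4,5-diisopropoxy-2-methylphenyl)methanimine F4. Lateral lithiation of its methyl group (lithium 2,2,6,6-tetramethylpiperidide, THF, −78 °C), transmetalation with ZnCl2 and Negishi coupling of the benzylic zinc reagent with iodide 6 (Pd2(dba)3, SPhos), followed by mild acid hydrolysis of the imine, would return 7.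

**Further compounds**
F1 | step 7 | cis-1-(3-acetoxy-4-isopropoxyphenyl)-3-hydroxy-5,6-diisopropoxy-1,3-dihydro-2-benzothiophene 2,2-dioxide (racemic) | O[C@H]1c2cc(OC(C)C)c(OC(C)C)cc2[C@@H](c2ccc(OC(C)C)c(OC(C)=O)c2)S1(=O)=O
F2 | step 8 | bis[(1S)-2-methoxy-2-oxo-1-phenylethyl] (1R,2R,3S,4R)-1-(3-acetoxy-4-isopropoxyphenyl)-4-[(tert-butyldimethylsilyl)oxy]-6,7-diisopropoxy-1,2,3,4-tetrahydronaphthalene-2,3-dicarboxylate | COC(=O)[C@@H](OC(=O)[C@@H]1[C@@H](O[Si](C)(C)C(C)(C)C)c2cc(OC(C)C)c(OC(C)C)cc2[C@@H](c2ccc(OC(C)C)c(OC(C)=O)c2)[C@H]1C(=O)O[C@H](C(=O)OC)c1ccccc1)c1ccccc1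
F3 | step 8 | dimethyl (1R,2S,3R,4R)-4-[(tert-butyldimethylsilyl)oxy]-1-(3-hydroxy-4-isopropoxyphenyl)-6,7-diisopropoxy-1,2,3,4-tetrahydronaphthalene-2,3-dicarboxylate | COC(=O)[C@H]1[C@@H](O[Si](C)(C)C(C)(C)C)c2cc(OC(C)C)c(OC(C)C)cc2[C@@H](c2ccc(OC(C)C)c(O)c2)[C@@H]1C(=O)OC
F4 | step 5 | (E)-N-cyclohexyl-1-(4,5-diisopropoxy-2-methylphenyl)methanimine | Cc1cc(OC(C)C)c(OC(C)C)cc1/C=N/C1CCCCC1
A1 | direct plan | dimethyl (1S,2S,3R)-3-[3-acetoxy-4-(benzyloxy)phenyl]-1-[3,4-bis(benzyloxy)benzoyl]cyclopropane-1,2-dicarboxylate | COC(=O)[C@H]1[C@H](c2ccc(OCc3ccccc3)c(OC(C)=O)c2)[C@@]1(C(=O)OC)C(=O)c1ccc(OCc2ccccc2)c(OCc2ccccc2)c1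
A2 | direct plan | dimethyl (1R,2S)-1-[3-acetoxy-4-(benzyloxy)phenyl]-6,7-bis(benzyloxy)-4-hydroxy-1,2-dihydronaphthalene-2,3-dicarboxylate | COC(=O)C1=C(O)c2cc(OCc3ccccc3)c(OCc3ccccc3)cc2[C@@H](c2ccc(OCc3ccccc3)c(OC(C)=O)c2)[C@@H]1C(=O)OC
A3 | direct plan | dimethyl (1R,2S)-6,7-bis(benzyloxy)-1-[4-(benzyloxy)-3-hydroxyphenyl]-1,2-dihydronaphthalene-2,3-dicarboxylate | COC(=O)C1=Cc2cc(OCc3ccccc3)c(OCc3ccccc3)cc2[C@@H](c2ccc(OCc3ccccc3)c(O)c2)[C@@H]1C(=O)OC
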